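The oxolane ring is cut into its C2–O1–C5 ether triad and its C3–C4 pair. A nonstabilised carbonyl ylide (ArCH=O⁺–CH2⁻), carrying the complete, protected threo side chain, adds across the Z double bond of an enantiopure γ-aryl butenolide, forming C5–C4 and C2–C3 in one (3+2) cycloaddition. The step exploits the cis relation of the C3 hydroxymethyl and C4 benzyl groups: tied together as a lactone through an oxygenated benzylic carbon, they enforce the Z alkene, and that temporary stereocentre steers the face; it is then erased by hydrogenolysis. The ylide precursor is an α-silyl chloromethyl ether made by Evans glycolate aldol chemistry.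

Key step: step 11

Remark: in step 9 the (S,S)-ProPhenol ligand is assumed to deliver the (R)-carbinol; should it deliver the other face, its antipode is used and nothing else changes.

Step 1
Reactants: 1 4-bromo-2-methoxyphenol; 2 (R)-4-benzyl-3-(chloroacetyl)oxazolidin-2-one
Product: 3 (R)-4-benzyl-3-[(4-bromo-2-methoxyphenoxy)acetyl]oxazolidin-2-one
Conditions: K2CO3, NaI (cat.), acetone, rt to 40 °C
Reagents that add atoms: none
Why: Williamson-type SN2 displacement of the activated α-chloro imide by the phenoxide should give the aryloxyacetyl imide without touching the auxiliary stereocentre.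

Step 2
Reactants: 3 (R)-4-benzyl-3-[(4-bromo-2-methoxyphenoxy)acetyl]oxazolidin-2-one; 4 4-(benzyloxy)-3-methoxybenzaldehyde
Product: 6 (R)-4-benzyl-3-[(2R,3S)-3-(4-(benzyloxy)-3-methoxyphenyl)-2-(4-bromo-2-methoxyphenoxy)-3-hydroxypropanoyl]oxazolidin-2-one, via boron enolate 5 (not isolated)
Conditions: Bu2BOTf, iPr2NEt, CH2Cl2, −78 to 0 °C; then 4, −78 to 0 °C; pH 7 buffer, MeOH, H2O2
Reagents that add atoms: none
Why: Evans syn-aldol of the Z-boron enolate of the glycolate-type imide through a Zimmerman–Traxler chair, in which the (R)-benzyl auxiliary sets C2 (R) and C3 (S), the syn (threo) aryloxy/hydroxy pair of the side chain.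

Step 3
Reactants: 6 the aldol imide
Product: 7 (1S,2S)-1-[4-(benzyloxy)-3-methoxyphenyl]-2-(4-bromo-2-methoxyphenoxy)propane-1,3-diol (threo)
Conditions: NaBH4, THF–H2O, 0 °C to rt
Reagents that add atoms: none
Why: Reductive cleavage of the N-acyloxazolidinone by borohydride should give the primary alcohol and release the auxiliary while both stereocentres stay untouched.

Step 4
Reactants: 7 the threo 1,3-diol
Product: 8 (2R,4S,5S)-4-[4-(benzyloxy)-3-methoxyphenyl]-5-(4-bromo-2-methoxyphenoxy)-2-phenyl-1,3-dioxane
Conditions: PhCH(OMe)2, PPTS (cat.), CH2Cl2, rt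
Reagents that add atoms: benzaldehyde dimethyl acetal, COC(OC)c1ccccc1
Why: Acid-catalysed transacetalisation should give the six-membered benzylidene acetal under thermodynamic control (2-phenyl and 4-aryl equatorial, 5-aryloxy axial), masking both hydroxyls against the ylide with a group that later leaves by hydrogenolysis.

Step 5
Reactants: 8 the aryl bromide
Product: 10 4-{[(2R,4S,5S)-4-(4-(benzyloxy)-3-methoxyphenyl)-2-phenyl-1,3-dioxan-5-yl]oxy}-3-methoxybenzaldehyde, via aryllithium 9 (not isolated)
Conditions: n-BuLi, THF, −78 °C; DMF, −78 °C to rt; H2O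
Reagents that add atoms: N,N-dimethylformamide, CN(C)C=O
Why: Bromine–lithium exchange is faster than any deprotonation at −78 °C and Bouveault-type formylation of the aryllithium should give the aldehyde.

Step 6
Reactants: 10 the aldehyde
Product: 11 [dimethyl(phenyl)silyl]{4-[(2R,4S,5S)-dioxanyloxy]-3-methoxyphenyl}methanol, the α-hydroxysilane of 10 (both carbinol epimers)
Conditions: PhMe2SiLi, THF, −78 °C; AcOH, −78 °C
Reagents that add atoms: dimethyl(phenyl)silyllithium, [Li][Si](C)(C)c1ccccc1
Why: 1,2-addition of the silyllithium to the aldehyde with a cold acidic quench (forestalling Brook rearrangement, already slowed by the electron-rich ring) should give the α-hydroxysilane, whose new centre is formed unselectively but becomes the planar ylide carbon.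

Step 7
Reactants: 11 the α-hydroxysilane
Product: 12 methylthiomethyl ether of 11 (both epimers)
Conditions: Me2S, dibenzoyl peroxide, MeCN, 0 °C
Reagents that add atoms: dimethyl sulfide, CSC
Why: Pummerer-type methylthiomethylation (the methyl(methylene)sulfonium ion formed from Me2S and the peroxide is trapped by the alcohol) works without base and so avoids Brook rearrangement of the α-silyl alkoxide.

Step 8
Reactants: 12 the methylthiomethyl ether
Product: 13 chloromethyl ether of 11 (both epimers), used crude
Conditions: SO2Cl2, CH2Cl2, −78 to 0 °C; evaporation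
Reagents that add atoms: sulfuryl chloride, O=S(=O)(Cl)Cl
Why: Chlorinolysis of the O,S-acetal (S-chlorination, loss of MeSCl, chloride capture of the oxocarbenium ion) should give the chloromethyl ether without free HCl, so the acetal and the benzylic silane survive.

Step 9
Reactants: 4 4-(benzyloxy)-3-methoxybenzaldehyde; 14 methyl propiolate
Product: 15 methyl (R)-4-[4-(benzyloxy)-3-methoxyphenyl]-4-hydroxybut-2-ynoate
Conditions: Me2Zn, (S,S)-ProPhenol (cat.), Ph3P=O (cat.), toluene, 4 °C; aq. NH4Cl
Reagents that add atoms: none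
Why: Dinuclear zinc ProPhenol-catalysed asymmetric alkynylation of the aryl aldehyde, in which the chiral zinc complex selects the aldehyde face and sets the carbinol centre (R).

Step 10
Reactants: 15 the propargylic alcohol
Product: 17 (S)-5-[4-(benzyloxy)-3-methoxyphenyl]furan-2(5H)-one, via Z-hydroxy enoate 16 (not isolated)
Conditions: H2 (1 atm), Pd/CaCO3 poisoned with Pb(OAc)2 (Lindlar catalyst), quinoline, EtOAc, rt; then PPTS (cat.), rt
Reagents that add atoms: none
Why: syn semi-hydrogenation over the poisoned palladium catalyst should give the Z-hydroxy enoate, which lactonises with loss of methanol, the untouched carbinol centre becoming C5 (S) of the butenolide.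

Step 11
Reactants: 13 the α-silyl chloromethyl ether; 17 (S)-5-[4-(benzyloxy)-3-methoxyphenyl]furan-2(5H)-one
Product: 19 (3S,3aR,6S,6aS)-3-[4-(benzyloxy)-3-methoxyphenyl]-6-{4-[(2R,4S,5S)-4-(4-(benzyloxy)-3-methoxyphenyl)-2-phenyl-1,3-dioxan-5-yl]oxy-3-methoxyphenyl}tetrahydro-1H,3H-furo[3,4-c]furan-1-one, via carbonyl ylide 18 (not isolated)
Conditions: CsF, 17 (2 equiv), MeCN, rt, slow addition of 13
Reagents that add atoms: none
Why: Fluoride attacks silicon of 13 and chloride leaves from the chloromethyl ether (1,3-elimination), giving the nonstabilised carbonyl ylide 18, which adds as a 4π dipole across C3=C4 of 17 in a concerted, asynchronous suprafacial (3+2) cycloaddition; the closest known reaction type is the fluoride-induced generation of carbonyl ylides from α-silyl α'-chloro ethers and their cycloaddition to electron-poor alkenes. The oxolane ring closes by this intermolecular [π4s+π2s] union of both C–C bonds (were it stepwise, conjugate addition of the CH2 terminus followed by 5-(enolexo)-endo-trig collapse of the lactone enolate onto the aryl oxocarbenium ion). The cis ring fusion at C3a and C6a is fixed by the Z double bond held in the lactone ring and by suprafacial addition, and their absolute configuration is relayed from C5 of 17, the dipole adding to the face anti to the C5 aryl group. C6, the future C2 of the oxolane, is set by the exo approach, in which the ylide aryl group points away from the lactone ring and ends trans to the lactone carbonyl. The step needs regioselectivity (CH2 terminus to the β-carbon, ArCH terminus to the α-carbon), which the electron-rich aryl should secure by placing oxocarbenium character on the benzylic carbon and carbanion character on the unhindered CH2 terminus, and it needs the cycloaddition to outrun γ-deprotonation of 17, which sparingly soluble CsF and slow ylide release favour.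

Step 12
Reactants: 19 the bicyclic lactone
Product: 20 (2S,3S,4R)-2-{4-[(1S,2S)-1,3-dihydroxy-1-(4-hydroxy-3-methoxyphenyl)propan-2-yl]oxy-3-methoxyphenyl}-4-(4-hydroxy-3-methoxybenzyl)oxolane-3-carboxylic acid
Conditions: H2 (3 atm), Pd(OH)2/C, THF–EtOAc, AcOH (cat.), rt
Reagents that add atoms: none
Why: Catalytic hydrogenolysis should cleave the benzylic C–O bond of the lactone (a carboxylate leaving group on a carbon that becomes p-hydroxybenzylic once its benzyl ether is gone) to give the benzyl group and the acid, and should remove both benzyl ethers and the benzylidene acetal, while the poorer leaving groups at the oxolane C2–O bond and the side-chain benzylic C–OH, and all five stereocentres, should persist.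

Step 13
Reactants: 20 the carboxylic acid
Product: 21 (1S,2S)-1-(4-hydroxy-3-methoxyphenyl)-2-{4-[(2S,3R,4R)-4-(4-hydroxy-3-methoxybenzyl)-3-(hydroxymethyl)oxolan-2-yl]-2-methoxyphenoxy}propane-1,3-diol (CNP0226724.1)
Conditions: BH3·THF (excess), THF, 0 °C to rt; MeOH
Reagents that add atoms: none
Why: Borane reduces the carboxylic acid chemoselectively through its acyloxyborane, the free phenols and alcohols only consuming reagent as borates that methanolysis releases, so the hydroxymethyl group at C3 should form without epimerisation.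

Compound list
1 | 4-bromo-2-methoxyphenol | COc1cc(Br)ccc1O | starting material
2 | (R)-4-benzyl-3-(chloroacetyl)oxazolidin-2-one | O=C(CCl)N1C(=O)OC[C@H]1Cc1ccccc1 | starting material
3 | (R)-4-benzyl-3-[(4-bromo-2-methoxyphenoxy)acetyl]oxazolidin-2-one | COc1cc(Br)ccc1OCC(=O)N1C(=O)OC[C@H]1Cc1ccccc1 | intermediate
4 | 4-(benzyloxy)-3-methoxybenzaldehyde | COc1cc(C=O)ccc1OCc1ccccc1 | starting material
5 | Z-dibutylboron enolate of 3 | CCCCB(CCCC)O/C(=C\Oc1ccc(Br)cc1OC)N1C(=O)OC[C@H]1Cc1ccccc1 | intermediate
6 | (R)-4-benzyl-3-[(2R,3S)-3-(4-(benzyloxy)-3-methoxyphenyl)-2-(4-bromo-2-methoxyphenoxy)-3-hydroxypropanoyl]oxazolidin-2-one | COc1cc(Br)ccc1O[C@@H](C(=O)N1C(=O)OC[C@H]1Cc1ccccc1)[C@@H](O)c1ccc(OCc2ccccc2)c(OC)c1 | intermediate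
7 | (1S,2S)-1-[4-(benzyloxy)-3-methoxyphenyl]-2-(4-bromo-2-methoxyphenoxy)propane-1,3-diol | COc1cc(Br)ccc1O[C@@H](CO)[C@@H](O)c1ccc(OCc2ccccc2)c(OC)c1 | intermediate
8 | (2R,4S,5S)-4-[4-(benzyloxy)-3-methoxyphenyl]-5-(4-bromo-2-methoxyphenoxy)-2-phenyl-1,3-dioxane | COc1cc(Br)ccc1O[C@H]1CO[C@@H](c2ccccc2)O[C@H]1c1ccc(OCc2ccccc2)c(OC)c1 | intermediate
9 | aryllithium from 8 (lithium in place of bromine) | [Li]c1ccc(O[C@H]2CO[C@@H](c3ccccc3)O[C@H]2c2ccc(OCc3ccccc3)c(OC)c2)c(OC)c1 | intermediate
10 | 4-{[(2R,4S,5S)-4-(4-(benzyloxy)-3-methoxyphenyl)-2-phenyl-1,3-dioxan-5-yl]oxy}-3-methoxybenzaldehyde | COc1cc(C=O)ccc1O[C@H]1CO[C@@H](c2ccccc2)O[C@H]1c1ccc(OCc2ccccc2)c(OC)c1 | intermediate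
11 | α-hydroxysilane of 10, ArCH(OH)SiMe2Ph, both carbinol epimers | COc1cc(C(O)[Si](C)(C)c2ccccc2)ccc1O[C@H]1CO[C@@H](c2ccccc2)O[C@H]1c1ccc(OCc2ccccc2)c(OC)c1 | intermediate
12 | methylthiomethyl ether of 11, ArCH(OCH2SMe)SiMe2Ph, both epimers | COc1cc(C(OCSC)[Si](C)(C)c2ccccc2)ccc1O[C@H]1CO[C@@H](c2ccccc2)O[C@H]1c1ccc(OCc2ccccc2)c(OC)c1 | intermediate
13 | chloromethyl ether of 11, ArCH(OCH2Cl)SiMe2Ph, both epimers | COc1cc(C(OCCl)[Si](C)(C)c2ccccc2)ccc1O[C@H]1CO[C@@H](c2ccccc2)O[C@H]1c1ccc(OCc2ccccc2)c(OC)c1 | intermediate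
14 | methyl propiolate | C#CC(=O)OC | starting material
15 | methyl (R)-4-[4-(benzyloxy)-3-methoxyphenyl]-4-hydroxybut-2-ynoate | COC(=O)C#C[C@H](O)c1ccc(OCc2ccccc2)c(OC)c1 | intermediate
16 | methyl (S,Z)-4-[4-(benzyloxy)-3-methoxyphenyl]-4-hydroxybut-2-enoate | COC(=O)/C=C\[C@H](O)c1ccc(OCc2ccccc2)c(OC)c1 | intermediate
17 | (S)-5-[4-(benzyloxy)-3-methoxyphenyl]furan-2(5H)-one | O=C1C=C[C@@H](c2ccc(OCc3ccccc3)c(OC)c2)O1 | intermediate
18 | carbonyl ylide ArCH=O(+)–CH2(−) carrying the benzylidene-protected side chain | [CH2-][O+]=Cc1ccc(O[C@H]2CO[C@@H](c3ccccc3)O[C@H]2c2ccc(OCc3ccccc3)c(OC)c2)c(OC)c1 | intermediate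
19 | (3S,3aR,6S,6aS)-3-[4-(benzyloxy)-3-methoxyphenyl]-6-{4-[(2R,4S,5S)-4-(4-(benzyloxy)-3-methoxyphenyl)-2-phenyl-1,3-dioxan-5-yl]oxy-3-methoxyphenyl}tetrahydro-1H,3H-furo[3,4-c]furan-1-one (cis-fused, both aryl groups exo) | O=C1O[C@H](c2ccc(OCc3ccccc3)c(OC)c2)[C@H]2CO[C@H](c3ccc(O[C@H]4CO[C@@H](c5ccccc5)O[C@H]4c4ccc(OCc5ccccc5)c(OC)c4)c(OC)c3)[C@@H]12 | intermediate
20 | (2S,3S,4R)-2-{4-[(1S,2S)-1,3-dihydroxy-1-(4-hydroxy-3-methoxyphenyl)propan-2-yl]oxy-3-methoxyphenyl}-4-(4-hydroxy-3-methoxybenzyl)oxolane-3-carboxylic acid | COc1cc(C[C@H]2CO[C@H](c3ccc(O[C@@H](CO)[C@@H](O)c4ccc(O)c(OC)c4)c(OC)c3)[C@H]2C(=O)O)ccc1O | intermediate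
21 | (1S,2S)-1-(4-hydroxy-3-methoxyphenyl)-2-{4-[(2S,3R,4R)-4-(4-hydroxy-3-methoxybenzyl)-3-(hydroxymethyl)oxolan-2-yl]-2-methoxyphenoxy}propane-1,3-diol | COc1cc(C[C@H]2CO[C@H](c3ccc(O[C@@H](CO)[C@@H](O)c4ccc(O)c(OC)c4)c(OC)c3)[C@H]2CO)ccc1O | target

Total step count: 13. Longest linear sequence: 11 steps (steps 1 to 8, then 11, 12 and 13); steps 9 and 10 form the second branch.

Steps most likely to fail

Step 11. Fluoride may act as a base on butenolide 17 (γ-deprotonation, hence racemisation, double-bond migration and protonation of the ylide), or the cycloaddition may show poor regio- or exo/endo control. The fallback builds the oxolane by classical aldol and cyclodehydration chemistry; it sets out from 17 and 10 and comes back at 21. Butenolide 17 is hydroxymethylated at C4, anti to the aryl group, by benzophenone-sensitised photoaddition of methanol (MeOH, Ph2CO, hν 350 nm) to give (4R,5S)-5-[4-(benzyloxy)-3-methoxyphenyl]-4-(hydroxymethyl)dihydrofuran-2(3H)-one F1. Hydrogenolysis (H2, Pd/C, AcOH) cleaves its benzylic lactone C–O bond and the benzyl ether, and the hydroxy acid relactonises onto the new CH2OH to give (R)-4-(4-hydroxy-3-methoxybenzyl)dihydrofuran-2(3H)-one F2, the configuration being relayed from C5 to C4. The dianion of F2 (LiHMDS, THF, −78 °C) should add to aldehyde 10 anti to the benzyl group and give the (3S,4R)-trans aldol lactone F3 (both carbinol epimers). LiAlH4 reduces F3 to the triol F4. CSA (cat.) in CH2Cl2 at 0 °C ionises the p-alkoxybenzylic carbinol of F4, and the hydroxymethyl group on the benzyl-bearing carbon should close the oxolane 2,3-trans to give the benzyl- and benzylidene-protected target F5. H2 over Pd(OH)2/C then removes the benzyl ether and the acetal and gives 21.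

Step 12. The conditions needed to cleave the lactone C–O bond may also hydrogenolyse the oxolane C2–O bond or the side-chain benzylic C–O bond, or the lactone cleavage may stall. The fallback replaces catalytic C–O hydrogenolysis by elimination and conjugate reduction; it sets out from 19 and comes back at 20. Brief hydrogenolysis (H2, 1 atm, Pd/C, EtOAc) is stopped once the benzyl ethers and the acetal are gone, giving the free-phenol lactone F6. NaBH4 in aqueous NaOH–THF at rt then lets the phenoxide expel the lactone carboxylate to form the p-quinone methide acid F7, which takes up hydride at the benzylic carbon and gives 20 after acidification; the other p-hydroxybenzylic carbon carries only hydroxide as leaving group and should not ionise at rt.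

Step 8. Sulfuryl chloride or the released sulfenyl chloride may chlorinate or sulfenylate the electron-rich rings, and the α-silyl benzylic ether may ionise. The fallback uses the regioisomeric ylide precursor, with silicon on the CH2 carbon and chloride on the benzylic carbon, which bypasses steps 6 to 8; it sets out from 10 and comes back at 19. Aldehyde 10 is acetalised with (trimethylsilyl)methanol (PPTS cat., MgSO4, benzene) to give the bis[(trimethylsilyl)methyl] acetal F8. Acetyl chloride (ZnCl2 cat., CH2Cl2, 0 °C) exchanges one alkoxy group for chloride and gives the α-chlorobenzyl (trimethylsilyl)methyl ether F9, which is used crude. CsF in MeCN with 17 desilylates the CH2 carbon with loss of chloride and gives the same ylide 18 and hence 19.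

Further compounds
F1 | step 11 | (4R,5S)-5-[4-(benzyloxy)-3-methoxyphenyl]-4-(hydroxymethyl)dihydrofuran-2(3H)-one | O=C1C[C@H](CO)[C@@H](c2ccc(OCc3ccccc3)c(OC)c2)O1
F2 | step 11 | (R)-4-(4-hydroxy-3-methoxybenzyl)dihydrofuran-2(3H)-one | COc1cc(C[C@H]2COC(=O)C2)ccc1O
F3 | step 11 | (3S,4R)-3-[hydroxy(aryl)methyl]-4-(4-hydroxy-3-methoxybenzyl)dihydrofuran-2(3H)-one, aryl as in 10, both carbinol epimers | COc1cc(C[C@H]2COC(=O)[C@@H]2C(O)c2ccc(O[C@H]3CO[C@@H](c4ccccc4)O[C@H]3c3ccc(OCc4ccccc4)c(OC)c3)c(OC)c2)ccc1O
F4 | step 11 | triol from reduction of F3: 2-(4-hydroxy-3-methoxybenzyl)-3-[hydroxy(aryl)methyl]butane-1,4-diol, both carbinol epimers | COc1cc(C[C@@H](CO)[C@H](CO)C(O)c2ccc(O[C@H]3CO[C@@H](c4ccccc4)O[C@H]3c3ccc(OCc4ccccc4)c(OC)c3)c(OC)c2)ccc1O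
F5 | step 11 | 21 with the side-chain diol as benzylidene acetal and the side-chain phenol as benzyl ether | COc1cc(C[C@H]2CO[C@H](c3ccc(O[C@H]4CO[C@@H](c5ccccc5)O[C@H]4c4ccc(OCc5ccccc5)c(OC)c4)c(OC)c3)[C@H]2CO)ccc1O
F6 | step 12 | 19 without benzyl ethers and acetal: the bicyclic lactone with two free phenols and the free side-chain diol | O=C1O[C@H](c2ccc(O)c(OC)c2)[C@H]2CO[C@H](c3ccc(O[C@@H](CO)[C@@H](O)c4ccc(O)c(OC)c4)c(OC)c3)[C@@H]12
F7 | step 12 | p-quinone methide acid from F6 | COC1=CC(=C[C@H]2CO[C@H](c3ccc(O[C@@H](CO)[C@@H](O)c4ccc(O)c(OC)c4)c(OC)c3)[C@H]2C(=O)O)C=CC1=O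
F8 | step 8 | bis[(trimethylsilyl)methyl] acetal of 10 | COc1cc(C(OC[Si](C)(C)C)OC[Si](C)(C)C)ccc1O[C@H]1CO[C@@H](c2ccccc2)O[C@H]1c1ccc(OCc2ccccc2)c(OC)c1
F9 | step 8 | α-chlorobenzyl (trimethylsilyl)methyl ether from F8, both epimers | COc1cc(C(Cl)OC[Si](C)(C)C)ccc1O[C@H]1CO[C@@H](c2ccccc2)O[C@H]1c1ccc(OCc2ccccc2)c(OC)c1
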